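The ratio that matters for the target is its rate of formation over its rate of destruction by starting material, and the concentration of starting material stands in both, so it cancels. What remains is the **balance share**: the fraction of the charge standing as target at which the path to target and the path to side product run equally fast, the rate constant of formation over the product of the side-product constant and the charge. While starting material lasts, target climbs towards this share, whatever fraction of the charge is left.

| flask | starting material | protic impurity | temperature | time |
|---|---|---|---|---|
| teal | 0.20 mM | 0.0600 mM | −15 °C | 1.0 min |
| blue | 0.20 mM | 0.0600 mM | 0 °C | 1.0 min |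
| ochre | 0.20 mM | 0.0600 mM | 15 °C | 1.0 min |

- the flask that comes out highest in amount of target, in percent of the starting material charged, or "all alike" when all lie within 1.5 percentage points (teal / blue / ochre / all alike)
- target at the end, in percent of the starting material charged, teal
- target at the end, in percent of the starting material charged, blue
- target at the end, in percent of the starting material charged, ochre

- percentages count the starting material that a species holds: one side product or homo dimer counts as two
- a step written with two of one species runs at k times the square of its concentration and takes two of it each time
- constants are those at 0 °C; use the activation energies and enthalpies for any other temperature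
- in a conversion other conformer counts as not yet reacted

    other conformer → isomer of the product (k1 = 0.032 s⁻¹, Ea1 = 83.0 kJ mol⁻¹)
    starting material → target (k2 = 0.016 s⁻¹, Ea2 = 75.0 kJ mol⁻¹)
    starting material + target → side product (k3 = 330 L mol⁻¹ s⁻¹, Ea3 = 38.0 kJ mol⁻¹)
    2 starting material → homo dimer (k4 = 0.060 L mol⁻¹ s⁻¹, Ea4 = 61.0 kJ mol⁻¹)
    target ⇌ isomer of the product (K5 = 0.38, k5 = 0.022 s⁻¹, Ea5 = 70.0 kJ mol⁻¹, ΔH5 = −6.00 kJ mol⁻¹)
    starting material ⇌ other conformer (K6 = 1.3, k6 = 0.010 s⁻¹, Ea6 = 82.0 kJ mol⁻¹, ΔH6 = −14.0 kJ mol⁻¹)
    other conformer + protic impurity → quenched substrate (k7 = 760 L mol⁻¹ s⁻¹, Ea7 = 39.0 kJ mol⁻¹)
    (constants at 0 °C)

For blue I get 24.2 %. The path to target has the higher activation energy, 75.0 kJ mol⁻¹ against 38.0 kJ mol⁻¹, so the share rises with warmth: 9.41 % in teal and 56.6 % in ochre.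

How near a flask comes depends on its exposure, the time integral of the fraction of charge still present as starting material. Target's loss is pseudo-first-order, with a constant proportional to that fraction, so leaving the isomer aside, target reaches the balance share times one minus the exponential of minus the side-product constant, the charge and the exposure multiplied together.

For the exposure I let starting material decay by its two first-order exits, to target and to other conformer. That gives 0.00358 s⁻¹ in teal, 0.0260 s⁻¹ in blue and 0.155 s⁻¹ in ochre. Over 1.0 min the exposures are 54.0 s, 30.4 s and 6.46 s.

The fractions of the balance share reached are then 74.0 % in teal, 86.5 % in blue and 63.9 % in ochre. I commit to 6.96 % for teal and 21.0 % for blue, and provisionally to 36.2 % for ochre.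

The weak link is ochre's supply of target: I counted just the direct path, yet other conformer passes to isomer of the product, which can run back to target. In ochre, other conformer leaves for isomer at 0.214 s⁻¹, for quenched substrate at 0.111 s⁻¹ and back to starting material at 0.0695 s⁻¹, so 54.2 % of what enters reaches isomer and 17.6 % returns. Net, starting material in ochre then decays at 0.143 s⁻¹, which makes the exposure 6.98 s. The isomer equilibrium constant there is 0.331, and target and isomer relax at 0.440 s⁻¹, faster than that decay, so I treat them as one pool at equilibrium, 75.1 % of it target. With the supply through isomer added, the balance share of target in ochre becomes 79.1 %, and since the side-product path takes from the pool through its target share, the fraction reached is 56.3 %. So ochre stands at 44.5 %, with the exposure still leaving out the starting material taken by the path to side product, and my choice is ochre.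

The forecast names ochre, with 6.6 % (5.5 % to 7.5 %) for teal, 21 % (18 % to 24 %) for blue and 38 % (33 % to 43 %) for ochre, on the ground that “the warmest flask wins despite its larger losses”.

The simulation gives ochre as highest, with 6.47 % in teal, 21.2 % in blue and 41.1 % in ochre.

In ochre the path to target ran while starting material was there: at 0.0646 min target was being made 2.91 times as fast as it was used up, and by 0.500 min starting material had fallen to 0.379 %. From then to the asked time target stood at 41.1 %, below that flask's balance share of 56.6 %, with side product at 36.0 %. Blue, with a balance share of 24.2 %, held 24.6 % of target at 10.0 min, when its starting material stood at 0 %.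

(The constants come from no measurement; the rest is arithmetic.)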